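**Retrosynthetic overview**
1. The ester C3–O bond is cut to diol 21 and the (Z)-acid 26. The C11 carbinol goes back to an isopropenyl group (Mukaiyama hydration), and this to the C7–Br bond of bromodienone 17 (Suzuki coupling).
2. The strategy rests on ring B (C5–C10): a 4,4-disubstituted cyclohexa-2,5-dienone, C6=C7–C8(=O)–C9=C10, with quaternary C5 and a carbon substituent on C7. Without C7 it is the cyclopentenone C5–C6–C8–C9–C10, so ring B is made from silyl dienol ether 14 by inserting C7 (from CBr2) between C6 and C8.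
3. Cyclopentenone 12 comes from 1,7-enyne 10 by a Pauson–Khand reaction, which forms ring A (C5–C10) and the five-membered ring (C6–C8, C8–C9) together and sets C5 from C3 and C4.
4. Enyne 10 comes from an Evans syn-aldol of 1 with 2 (C3, C4), then Weinreb amide, methyl ketone and methylenation. Acid 26 comes from propargyl alcohol 22 by anti-carbomagnesiation, thiolation and oxidation.
5. Ring order: ring A and the five-membered ring together (step 6), then enlargement of the five-membered ring to ring B (step 8).

Key step: step 8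

Remark: atom numbers C1–C11 follow the eremophilane skeleton (ring A = C1, C2, C3, C4, C5, C10; ring B = C5–C10; C11 = carbinol carbon). In every bicyclic compound the C3 oxygen is trans to the C4 methyl and the C4 and C5 methyls are cis, as in the target; the SMILES strings are authoritative. Pent-4-ynal is taken as purchasable. The side-chain acid is not, and is made in steps 12–14.

**Step 1**
Reactants: 1 (S)-4-benzyl-3-propionyloxazolidin-2-one; 2 pent-4-ynal
Product: 5 (S)-4-benzyl-3-[(2S,3R)-3-hydroxy-2-methylhept-6-ynoyl]oxazolidin-2-one, via dibutylboron Z-enolate 3 (not isolated), via dibutylboron aldolate 4 (not isolated)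
Conditions: n-Bu2BOTf, i-Pr2NEt, CH2Cl2, 0 °C; then 2, −78 → 0 °C; pH 7 buffer, MeOH, H2O2, 0 °C
Reagents that add atoms: none
Why: Evans syn-aldol reaction: the Z-boron enolate should react through a closed chair transition state with the benzyl group shielding one face, setting the C4 methyl and C3 hydroxyl centres as the syn pair in the absolute sense needed.

**Step 2**
Reactants: 5 aldol adduct
Product: 6 (2S,3R)-3-hydroxy-N-methoxy-N,2-dimethylhept-6-ynamide
Conditions: MeNH(OMe)·HCl, AlMe3, THF/CH2Cl2, −10 → 0 °C; 0.5 M HCl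
Reagents that add atoms: N,O-dimethylhydroxylamine hydrochloride, CNOC.Cl
Why: Aluminium amide transamination (Weinreb amide formation): the free C3 hydroxyl binds aluminium and directs attack to the exocyclic imide carbonyl, so the auxiliary is released and C3 and C4 are not touched.

**Step 3**
Reactants: 6 hydroxy Weinreb amide
Product: 7 (2S,3R)-3-[(tert-butyldimethylsilyl)oxy]-N-methoxy-N,2-dimethylhept-6-ynamide
Conditions: TBSOTf, 2,6-lutidine, CH2Cl2, −78 → 0 °C
Reagents that add atoms: tert-butyldimethylsilyl triflate, CC(C)(C)[Si](C)(C)OS(=O)(=O)C(F)(F)F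
Why: Silyl ether formation with the triflate is fast on the hindered secondary alcohol, and the TBS group should survive the Grignard reagent, the ylide, cobalt carbonyl, amide and alkoxide bases and the cross-coupling.

**Step 4**
Reactants: 7 silyloxy Weinreb amide
Product: 9 (3S,4R)-4-[(tert-butyldimethylsilyl)oxy]-3-methyloct-7-yn-2-one, via magnesium hemiaminal chelate 8 (not isolated)
Conditions: MeMgBr, THF, −20 → 0 °C; aq. NH4Cl
Reagents that add atoms: methylmagnesium bromide, C[Mg]Br
Why: Weinreb ketone synthesis: the chelated tetrahedral adduct 8 is stable until the quench, so only one methyl adds, and any acetylide formed from the terminal alkyne by excess Grignard reagent is reprotonated on work-up.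

**Step 5**
Reactants: 9 methyl ketone
Product: 10 tert-butyl{[(3R,4R)-2,3-dimethyloct-1-en-7-yn-4-yl]oxy}dimethylsilane
Conditions: Ph3PCH3Br, KOt-Bu, THF, 0 °C → rt
Reagents that add atoms: methyltriphenylphosphonium bromide, C[P+](c1ccccc1)(c1ccccc1)c1ccccc1.[Br-]
Why: Wittig methylenation of the methyl ketone; the ylide is made with a slight deficit of base and used at 0 °C, so epimerisation at the α-carbon (C4 of the skeleton) and β-elimination of the silyloxy group should not compete.

**Step 6**
Reactants: 10 1,7-enyne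
Product: 12 (6R,7R,7aR)-6-[(tert-butyldimethylsilyl)oxy]-7,7a-dimethyl-1,4,5,6,7,7a-hexahydro-2H-inden-2-one, via hexacarbonyldicobalt alkyne complex 11 (not isolated)
Conditions: Co2(CO)8, CH2Cl2, rt; then NMO, 0 °C → rt
Reagents that add atoms: dicobalt octacarbonyl, O=C=[Co](=C=O)(=C=O)(=C=O)[Co](=C=O)(=C=O)(=C=O)=C=O
Why: Intramolecular Pauson–Khand [2+2+1] reaction forms C5–C10, C6–C8 and C8–C9; a chair-like tether with the C3 silyloxy and C4 methyl groups equatorial and C6 pseudo-equatorial (angular methyl axial) should place the C5 methyl cis to the C4 methyl, since the C5 epimer would need a 1,3-diaxial silyloxy/methyl contact.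

**Step 7**
Reactants: 12 bicyclic cyclopentenone
Product: 14 6-[(tert-butyldimethylsilyl)oxy]-7,7a-dimethyl-2-[(trimethylsilyl)oxy]-5,6,7,7a-tetrahydro-4H-indene (C6=C8 and C9=C10 diene), via lithium dienolate 13 (not isolated)
Conditions: LiN(i-Pr)2, THF, −78 °C; Me3SiCl, −78 → 0 °C; pentane, filtration, used crude
Reagents that add atoms: chlorotrimethylsilane, C[Si](C)(C)Cl
Why: Kinetic enolisation with the amide base removes an α′ proton at C6 (not a γ proton at C1) and O-silylation gives the 2-silyloxy diene, which cannot tautomerise because C5 is quaternary and is used at once because it is moisture-sensitive.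

**Step 8**
Reactants: 14 silyl dienol ether; 15 bromoform
Product: 17 (4aS,5R,6R)-3-bromo-6-[(tert-butyldimethylsilyl)oxy]-4a,5-dimethyl-5,6,7,8-tetrahydronaphthalen-2(4aH)-one (7-bromo dienone), via gem-dibromocyclopropane 16 (not isolated)
Conditions: CHBr3, KOt-Bu, pentane, −30 → 25 °C
Reagents that add atoms: none
Why: Dibromocarbene, formed from bromoform by α-elimination with KOt-Bu, adds as an electrophile in a concerted [2+1] step to C6=C8 and places C7 between C6 and C8 as the gem-dibromocyclopropane 16. On warming, 16 should lose the endo bromide with disrotatory two-electron electrocyclic opening of the C6–C8 bond (cyclopropyl to allyl cation), and the 2-bromo-1-silyloxyallyl cation then gives up Me3Si to bromide, leaving the C8 ketone next to C6=C7(Br). The closest known reaction is the dihalocarbene one-carbon ring enlargement of cyclopentanone silyl enol ethers to 2-halocyclohex-2-enones. Ring B is therefore closed by enlargement of the five-membered ring (C6–C7 and C7–C8 made, C6–C8 broken) and not by a cyclisation. No stereocentre forms, C3, C4 and C5 are untouched (the C4a label becomes S only because bromine changes the priorities), and the quaternary C5 blocks aromatisation of the dienone. The step needs chemoselectivity between the two diene double bonds, and the silyloxy group on C8 secures it by making C6=C8 more nucleophilic than the non-oxygenated, trisubstituted C9=C10.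

**Step 9**
Reactants: 17 7-bromo dienone; 18 isopropenylboronic acid pinacol ester
Product: 19 (4aR,5R,6R)-6-[(tert-butyldimethylsilyl)oxy]-4a,5-dimethyl-3-(prop-1-en-2-yl)-5,6,7,8-tetrahydronaphthalen-2(4aH)-one
Conditions: Pd(dppf)Cl2 (cat.), K3PO4, dioxane/H2O, 70 °C
Reagents that add atoms: none
Why: Suzuki–Miyaura coupling: the electron-poor C7–Br bond of the 2-bromoenone should add readily to zerovalent palladium, and the mild phosphate base leaves the dienone, the silyl ether and C5 untouched.

**Step 10**
Reactants: 19 7-isopropenyl dienone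
Product: 20 (4aR,5R,6R)-6-[(tert-butyldimethylsilyl)oxy]-3-(2-hydroxypropan-2-yl)-4a,5-dimethyl-5,6,7,8-tetrahydronaphthalen-2(4aH)-one
Conditions: Co(acac)2 (cat.), PhSiH3, O2 (1 atm), THF/i-PrOH, rt
Reagents that add atoms: dioxygen, O=O
Why: Mukaiyama hydration: a cobalt hydride should transfer a hydrogen atom to the terminal CH2 of the isopropenyl group, the most accessible alkene, the resulting radical is trapped by O2 at tertiary C11 rather than at the neopentyl C6, and the silane reduces the peroxide to the Markovnikov tertiary alcohol.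

**Step 11**
Reactants: 20 silyl-protected carbinol
Product: 21 (4aR,5R,6R)-6-hydroxy-3-(2-hydroxypropan-2-yl)-4a,5-dimethyl-5,6,7,8-tetrahydronaphthalen-2(4aH)-one
Conditions: HF·pyridine, THF/pyridine, 0 °C → rt
Reagents that add atoms: none
Why: Fluoride-mediated desilylation of the secondary TBS ether under buffered, weakly acidic conditions that should not ionise the tertiary allylic carbinol or rearrange the dienone.

**Step 12**
Reactants: 22 prop-2-yn-1-ol
Product: 24 (Z)-2-methyl-3-(methylsulfanyl)prop-2-en-1-ol, via Z-alkenylmagnesium alkoxide 23 (not isolated)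
Conditions: MeMgBr, CuI (cat.), THF, −10 °C → rt; then MeSSMe, 0 °C → rt; aq. NH4Cl
Reagents that add atoms: methylmagnesium bromide, C[Mg]Br; dimethyl disulfide, CSSC
Why: Copper-catalysed anti-carbomagnesiation of the propargylic alkoxide puts methyl on C2 and magnesium on C3 cis to CH2O (five-membered chelate), and sulfenylation of the alkenyl Grignard reagent with the disulfide proceeds with retention, so sulfur ends cis to the CH2OH group (Z).

**Step 13**
Reactants: 24 (Z)-allylic alcohol
Product: 25 (Z)-2-methyl-3-(methylsulfanyl)prop-2-enal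
Conditions: MnO2, CH2Cl2, rt; filtered and used at once
Reagents that add atoms: none
Why: Allylic oxidation with MnO2 is neutral and should not oxidise the sulfide, and immediate use limits Z to E drift of the push–pull enal.

**Step 14**
Reactants: 25 (Z)-enal
Product: 26 (Z)-2-methyl-3-(methylsulfanyl)prop-2-enoic acid
Conditions: NaClO2, NaH2PO4, 2-methyl-2-butene (large excess), t-BuOH/H2O, 0 °C
Reagents that add atoms: sodium chlorite, [Na+].[O-]Cl=O
Why: Pinnick oxidation: the sulfur is deactivated as a vinylogous thioester and hypochlorous acid is scavenged by the excess alkene, so the sulfide and the Z double bond should survive.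

**Step 15**
Reactants: 21 diol; 26 (Z)-acid
Product: 27 (1R,2R,8aR)-7-(2-hydroxypropan-2-yl)-1,8a-dimethyl-6-oxo-1,2,3,4,6,8a-hexahydronaphthalen-2-yl (2Z)-2-methyl-3-(methylsulfanyl)prop-2-enoate
Conditions: DCC, DMAP (cat.), CH2Cl2, 0 °C → rt
Reagents that add atoms: none
Why: Steglich esterification acylates the secondary C3 hydroxyl and leaves the tertiary C11 hydroxyl free, and catalytic DMAP at low temperature should limit isomerisation of the Z thioacrylate, which has no α-hydrogen for ketene formation.

**Compound list**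
1 | (S)-4-benzyl-3-propionyloxazolidin-2-one | CCC(=O)N1[C@@H](Cc2ccccc2)COC1=O | starting material
2 | pent-4-ynal | C#CCCC=O | starting material
3 | dibutylboron Z-enolate of 1 | C/C=C(\OB(CCCC)CCCC)N1[C@@H](Cc2ccccc2)COC1=O | intermediate
4 | O-dibutylboryl aldolate of 5 | C#CCC[C@@H](OB(CCCC)CCCC)[C@H](C)C(=O)N1[C@@H](Cc2ccccc2)COC1=O | intermediate
5 | (S)-4-benzyl-3-[(2S,3R)-3-hydroxy-2-methylhept-6-ynoyl]oxazolidin-2-one | C#CCC[C@@H](O)[C@H](C)C(=O)N1[C@@H](Cc2ccccc2)COC1=O | intermediate
6 | (2S,3R)-3-hydroxy-N-methoxy-N,2-dimethylhept-6-ynamide | C#CCC[C@@H](O)[C@H](C)C(=O)N(C)OC | intermediate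
7 | (2S,3R)-3-[(tert-butyldimethylsilyl)oxy]-N-methoxy-N,2-dimethylhept-6-ynamide | C#CCC[C@@H](O[Si](C)(C)C(C)(C)C)[C@H](C)C(=O)N(C)OC | intermediate
8 | bromomagnesium alkoxide of the tetrahedral methyl adduct of 7 (new carbon unassigned) | C#CCC[C@@H](O[Si](C)(C)C(C)(C)C)[C@H](C)C(C)(O[Mg]Br)N(C)OC | intermediate
9 | (3S,4R)-4-[(tert-butyldimethylsilyl)oxy]-3-methyloct-7-yn-2-one | C#CCC[C@@H](O[Si](C)(C)C(C)(C)C)[C@H](C)C(C)=O | intermediate
10 | tert-butyl{[(3R,4R)-2,3-dimethyloct-1-en-7-yn-4-yl]oxy}dimethylsilane | C#CCC[C@@H](O[Si](C)(C)C(C)(C)C)[C@H](C)C(C)=C | intermediate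
11 | hexacarbonyldicobalt complex of the alkyne of 10 | [CH]12[Co]3(=C=O)(=C=O)(=C=O)[Co]1(=C=O)(=C=O)(=C=O)C23CC[C@@H](O[Si](C)(C)C(C)(C)C)[C@H](C)C(C)=C | intermediate
12 | (6R,7R,7aR)-6-[(tert-butyldimethylsilyl)oxy]-7,7a-dimethyl-1,4,5,6,7,7a-hexahydro-2H-inden-2-one | CC(C)(C)[Si](C)(C)O[C@@H]1CCC2=CC(=O)C[C@]2(C)[C@H]1C | intermediate
13 | lithium dienolate of 12 (C6=C8, C9=C10) | CC(C)(C)[Si](C)(C)O[C@@H]1CCC2=CC(O[Li])=C[C@]2(C)[C@H]1C | intermediate
14 | 6-[(tert-butyldimethylsilyl)oxy]-7,7a-dimethyl-2-[(trimethylsilyl)oxy]-5,6,7,7a-tetrahydro-4H-indene, configuration as in 12 | CC(C)(C)[Si](C)(C)O[C@@H]1CCC2=CC(O[Si](C)(C)C)=C[C@]2(C)[C@H]1C | intermediate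
15 | bromoform | BrC(Br)Br | starting material
16 | gem-dibromocyclopropane across C6=C8 of 14 (C7 = CBr2, cyclopropane face unassigned) | CC(C)(C)[Si](C)(C)O[C@@H]1CCC2=CC3(O[Si](C)(C)C)C(Br)(Br)C3[C@]2(C)[C@H]1C | intermediate
17 | (4aS,5R,6R)-3-bromo-6-[(tert-butyldimethylsilyl)oxy]-4a,5-dimethyl-5,6,7,8-tetrahydronaphthalen-2(4aH)-one | CC(C)(C)[Si](C)(C)O[C@@H]1CCC2=CC(=O)C(Br)=C[C@]2(C)[C@H]1C | intermediate
18 | isopropenylboronic acid pinacol ester | C=C(C)B1OC(C)(C)C(C)(C)O1 | starting material
19 | (4aR,5R,6R)-6-[(tert-butyldimethylsilyl)oxy]-4a,5-dimethyl-3-(prop-1-en-2-yl)-5,6,7,8-tetrahydronaphthalen-2(4aH)-one | CC(C)(C)[Si](C)(C)O[C@@H]1CCC2=CC(=O)C(C(C)=C)=C[C@]2(C)[C@H]1C | intermediate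
20 | (4aR,5R,6R)-6-[(tert-butyldimethylsilyl)oxy]-3-(2-hydroxypropan-2-yl)-4a,5-dimethyl-5,6,7,8-tetrahydronaphthalen-2(4aH)-one | CC(C)(C)[Si](C)(C)O[C@@H]1CCC2=CC(=O)C(C(C)(C)O)=C[C@]2(C)[C@H]1C | intermediate
21 | (4aR,5R,6R)-6-hydroxy-3-(2-hydroxypropan-2-yl)-4a,5-dimethyl-5,6,7,8-tetrahydronaphthalen-2(4aH)-one | O[C@@H]1CCC2=CC(=O)C(C(C)(C)O)=C[C@]2(C)[C@H]1C | intermediate
22 | prop-2-yn-1-ol | C#CCO | starting material
23 | (Z)-3-(bromomagnesio)-2-methylprop-2-en-1-ol bromomagnesium alkoxide | Br[Mg]/C=C(/C)CO[Mg]Br | intermediate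
24 | (Z)-2-methyl-3-(methylsulfanyl)prop-2-en-1-ol | CS/C=C(/C)CO | intermediate
25 | (Z)-2-methyl-3-(methylsulfanyl)prop-2-enal | CS/C=C(/C)C=O | intermediate
26 | (Z)-2-methyl-3-(methylsulfanyl)prop-2-enoic acid | CS/C=C(/C)C(=O)O | intermediate
27 | (1R,2R,8aR)-7-(2-hydroxypropan-2-yl)-1,8a-dimethyl-6-oxo-1,2,3,4,6,8a-hexahydronaphthalen-2-yl (2Z)-2-methyl-3-(methylsulfanyl)prop-2-enoate (CNP0150028.1) | CS/C=C(/C)C(=O)O[C@@H]1CCC2=CC(=O)C(C(C)(C)O)=C[C@]2(C)[C@H]1C | target

**Step count:** 15 steps in total; longest linear sequence 12 steps (steps 1–11 and 15).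

**Steps most likely to fail**

1. Step 8 (carbene ring enlargement). The carbene may also cyclopropanate C9=C10, the alkoxide may cleave the trimethylsilyl enol ether before the carbene is captured, or the bromodienone may be degraded by excess base. The fallback sets out from 14 and inserts a CH2 unit instead. Simmons–Smith methylenation (Et2Zn, CH2I2) of the C6=C8 enol ether should give the siloxycyclopropane F1. FeCl3 in DMF should open the C6–C8 bond oxidatively to the ring-enlarged 6-chloro enone F2, and NaOAc in MeOH should eliminate HCl to the 7-unsubstituted dienone F3. I2/pyridine should then iodinate C7, the α-carbon of the arm whose β-carbon C6 carries hydrogen, to give the 7-iodo dienone F4. Suzuki coupling of F4 with 18 comes back to the route at 19.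

2. Step 6 (Pauson–Khand reaction). Insertion of a 1,1-disubstituted alkene in a 1,7-enyne may be slow, so that the alkyne complex oligomerises or loses cobalt, and facial control at C5 may be incomplete. The fallback sets out from 10 and builds the two rings one after the other. Markovnikov hydroiodination of the terminal alkyne (B-iodo-9-borabicyclo[3.3.1]nonane, then AcOH) should give the 2-iodo-1,7-diene F5. With Pd(PPh3)4 and K3PO4, a 6-exo Heck cyclisation onto the isopropenyl group should form C5–C10 and the quaternary C5 under the same chair control; the neopentyl palladium intermediate has no β-hydrogen and is intercepted by Suzuki coupling with 18, giving the ring A diene F6. Ozonolysis of both 1,1-disubstituted alkenes (O3, then Me2S) should give the 1,4-diketone F7, and aldol condensation (KOH, MeOH) of the methyl ketone carbon C9 onto the C10 ketone comes back to the route at 12.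

3. Step 10 (hydration). Hydrogen-atom transfer may also reach the dienone double bonds (over-reduction or α-oxygenation), and the delocalised radical may capture oxygen at C6 instead of C11. The fallback sets out from 17 and avoids radical chemistry; it replaces steps 9 and 10. Luche reduction (NaBH4, CeCl3, MeOH) should give the 7-bromo dienol F8. Deprotonation with MeLi, bromine–lithium exchange with t-BuLi at −78 °C and addition of acetone should give the dienyl diol F9. MnO2 should re-oxidise only the doubly allylic C8 alcohol, which comes back to the route at 20.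

**Further compounds**
F1 | step 8 | siloxycyclopropane from methylenation of C6=C8 of 14 | CC(C)(C)[Si](C)(C)O[C@@H]1CCC2=CC3(O[Si](C)(C)C)CC3[C@]2(C)[C@H]1C
F2 | step 8 | ring-enlarged 6-chloro enone (C6–Cl, C7H2, C8=O) | CC(C)(C)[Si](C)(C)O[C@@H]1CCC2=CC(=O)CC(Cl)[C@]2(C)[C@H]1C
F3 | step 8 | 6-[(tert-butyldimethylsilyl)oxy]-4a,5-dimethyl-5,6,7,8-tetrahydronaphthalen-2(4aH)-one | CC(C)(C)[Si](C)(C)O[C@@H]1CCC2=CC(=O)C=C[C@]2(C)[C@H]1C
F4 | step 8 | 3-iodo-6-[(tert-butyldimethylsilyl)oxy]-4a,5-dimethyl-5,6,7,8-tetrahydronaphthalen-2(4aH)-one | CC(C)(C)[Si](C)(C)O[C@@H]1CCC2=CC(=O)C(I)=C[C@]2(C)[C@H]1C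
F5 | step 6 | tert-butyl{[(3R,4R)-7-iodo-2,3-dimethylocta-1,7-dien-4-yl]oxy}dimethylsilane | C=C(I)CC[C@@H](O[Si](C)(C)C(C)(C)C)[C@H](C)C(C)=C
F6 | step 6 | ring A diene: 4-silyloxy-2,3-dimethyl-2-(2-methylallyl)-1-methylidenecyclohexane | CC(C)(C)[Si](C)(C)O[C@@H]1CCC(=C)[C@@](CC(C)=C)(C)[C@H]1C
F7 | step 6 | 1,4-diketone: 4-silyloxy-2,3-dimethyl-2-(2-oxopropyl)cyclohexanone | CC(C)(C)[Si](C)(C)O[C@@H]1CCC(=O)[C@@](CC(C)=O)(C)[C@H]1C
F8 | step 10 | 7-bromo dienol (C8–OH, both epimers) | CC(C)(C)[Si](C)(C)O[C@@H]1CCC2=CC(O)C(Br)=C[C@]2(C)[C@H]1C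
F9 | step 10 | 7-(2-hydroxypropan-2-yl) dienol (C8–OH, both epimers) | CC(C)(C)[Si](C)(C)O[C@@H]1CCC2=CC(O)C(C(C)(C)O)=C[C@]2(C)[C@H]1C
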